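**Numbering.** Compounds 1–18 are fixed by the steps below and used throughout; 18 is the target.

## Analysis of the target

Target 18 is a prenylated pyrano-dihydrochalcone. Its core is a 2,2-dimethyl-2H-chromene: benzene ring A (C4a, C5, C6, C7, C8, C8a) fused to a pyran ring (O1, C2, C3, C4). C6 carries a 3-(4-hydroxyphenyl)propanoyl chain ending in ring B, C7 a free hydroxyl, C8 a 3-methylbut-2-enyl (prenyl) group, and C5 is the only unsubstituted carbon of ring A. There is no stereocentre and no stereogenic double bond, so only regiochemistry and functional-group survival have to be controlled. The sensitive parts are the electron-rich C3=C4 bond (acid, electrophilic halogen, oxidants), the prenyl alkene, which a neighbouring free phenol captures under acid, the enolisable aryl ketone and the two phenols. The difficulty lies in ring A: it is a resorcinol whose two oxygens must be told apart (O1 in the pyran, O7 free), with the prenyl group on the carbon between them (C8) and the acyl group on the other flank of O7 (C6). Direct prenylation or pyran annulation of a 2,4-dihydroxyaryl ketone would give linear/angular and C/O regioisomers. The strategy rests on C2: it bears O1 and two methyl groups and is joined to a cis C3=C4 bond, which is the carbon pattern of a coumarin whose lactone carbonyl is C2. In a 7-oxygenated coumarin O1 and O7 differ from the outset, and the C7–C8 bond has the higher double-bond character, so a sigmatropic shift from O7 ends at C8 and leaves C6 as the only position ortho to O7.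

## Retrosynthetic reasoning

**18 ⇒ 17.** The last operation removes two methoxymethyl acetals from 17, one on O7 and one on the ring B phenol. No skeletal bond is cut. Both phenols stay masked through the organolithium chemistry, and the O7 acetal doubles as the directing group for the preceding step. The forward reaction must free both phenols without letting O7 add to the prenyl alkene or the chromene double bond take up solvent.

**17 ⇒ 11 + 14.** The C6–C(=O) bond is cut. It joins two halves of similar size, and C6 is the one ring carbon that can be addressed selectively: it is the only position ortho to the O7 acetal of chromene 11, because C8 is occupied. Forward, deprotonation at C6 gives aryllithium 15, which adds to the N-methoxy-N-methylamide 14; the chelated adduct 16 holds the ketone oxidation level until work-up. A Friedel–Crafts acylation would cut the same bond but needs Lewis acids that neither the chromene nor the prenyl group tolerates. Halogenation at C6 as a prelude to halogen–metal exchange would compete with attack on both alkenes.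

**14 ⇒ 13 ⇒ 12.** Amide 14 comes from 13 by O-protection, and 13 from phloretic acid 12 by amide formation. Ring B and the three-carbon chain are bought in one piece.

**11 ⇒ 8 (key disconnection).** Three bonds at C2 are cut together: both C2–CH3 bonds and O1–C2. C2 then becomes the lactone carbonyl of coumarin 8, with O1, the cis C3=C4 bond and C4a already in place. The cut is made here because this quaternary carbon can be assembled in one operation from a carbonyl at the acid oxidation level. Cutting the pyran at C4–C4a or O1–C8a instead would lead back to a resorcinol on which linear and angular annulation must be separated. Forward, two methyl nucleophiles must add to the carbonyl of 8 (through enone 9 to diol 10), and the phenol oxygen must then displace the tertiary allylic hydroxyl.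

**8 ⇒ 7 ⇒ 6 ⇒ 5.** The O7 acetal is removed to give phenol 7, and the C8–CH2 bond of the prenyl group is cut in a retro-Claisen sense, via dienone 6, to the 1,1-dimethylallyl ether 5. The bond is made intramolecularly from O7, so no free prenyl electrophile meets the ring, and the site is decided by the bond fixation of the coumarin (C7–C8 over C6–C7). The allyl unit is inverted in the shift, so the ether must carry the tertiary terminus on oxygen for the primary terminus to arrive on C8.

**5 ⇒ 4 ⇒ 1 + 2.** A tertiary allylic aryl ether cannot be made by direct substitution. The alkene is therefore traced back to the alkyne of 4, and the O7–C bond of 4 is cut to umbelliferone 1 and the tertiary propargylic alcohol 2, activated in the flask as its trifluoroacetate 3. A copper-stabilised propargylic cation equivalent accepts the phenoxide at the tertiary carbon. Forward, the alkyne must then be reduced to the alkene without touching the lactone double bond.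

## Alternatives that were turned down

**Alternative 1:** Ring A is taken apart completely by cutting C5–C6 and C7–C8, which gives dimethyl malonate A1 and 7-methylocta-1,6-dien-3-one A2.
- Forward key step: under alkoxide base A1 adds in a Michael reaction to the vinyl terminus of A2. The ketone α-carbon that carries the prenyl group then attacks one malonate ester in a Claisen condensation, giving methyl 2-hydroxy-3-(3-methylbut-2-en-1-yl)-4-oxocyclohex-2-ene-1-carboxylate A3 (racemic, enol form).
- For: the ester carbon (future C6), the two oxygens (future O7 and O1) and the prenyl group between them are placed by the connectivity of the acyclic partners. On regiochemical certainty this is as strong as the chosen route, arguably stronger, since no rearrangement selectivity is involved; the materials are cheap.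
- Against: A3 is at the wrong oxidation level and lacks the pyran ring and the side chain. Ring A must be dehydrogenated in the presence of the prenyl alkene, the two resulting phenols distinguished, the pyran annulated, and the ester turned into the aryl ketone. A2 is itself not an article of commerce.
- Comparison: the chosen route buys ring A aromatic, with O1, C2, C3 and C4 attached, in 1. It needs four steps to the key precursor 8 and no redox adjustment of the ring.

**Alternative 2:** The pyran is cut at C3–C4 and O1–C2, which leads to 5-{3-[4-(tert-butyldimethylsilyloxy)phenyl]propanoyl}-2,4-dihydroxy-3-(3-methylbut-2-en-1-yl)benzaldehyde A4, dibenzylamine A5 and 2-methylprop-1-enylboronic acid A6.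
- Forward key step: A4 and A5 form an iminium ion, and the boronate bound to the ortho phenol transfers its alkenyl group to the iminium carbon (C3–C4). Loss of A5 gives an ortho-quinone methide, and oxa-6π closure makes O1–C2, giving 3-[4-(tert-butyldimethylsilyloxy)phenyl]-1-[7-hydroxy-2,2-dimethyl-8-(3-methylbut-2-en-1-yl)-2H-chromen-6-yl]propan-1-one A7.
- For: the pyran is closed last, under nearly neutral conditions, on a substrate that already carries the whole acyl chain. A7 is one desilylation from 18, and no organolithium step on a chromene is needed. On mildness and convergence this plan is stronger than the chosen one.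
- Against: all of the difficulty moves into A4, a pentasubstituted benzene with a formyl and an acyl group, two phenols and a prenyl group between them. Making A4 means prenylating a resorcinol ketone between its hydroxyls and formylating the one remaining position, which is the regiochemical problem of the target undiminished. The aldehyde of A4 is also deactivated by a para hydroxyl and a strong hydrogen bond.
- Comparison: the chosen strategy offers instead a key precursor (8) whose substitution pattern is fixed by the coumarin skeleton and which is reached in four dependable steps.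

**Alternative 3:** Ring A is again built from acyclic pieces, by cutting C7–C8, C4a–C8a and C6–C7. The partners are (3E)-1-diazo-7-[4-(methoxymethoxy)phenyl]hept-3-ene-2,5-dione A8 and triisopropyl[(5-methylhex-4-en-1-yn-1-yl)oxy]silane A9.
- Forward key step: irradiation of A8 triggers a Wolff rearrangement to a vinylketene, which undergoes (2+2) cycloaddition with A9. Ring opening of the cyclobutenone and 6π closure of the dienylketene give, after tautomerisation, 1-[2-hydroxy-3-(3-methylbut-2-en-1-yl)-4-(triisopropylsilyloxy)phenyl]-3-[4-(methoxymethoxy)phenyl]propan-1-one A10.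
- For: one step sets acyl group, free hydroxyl, prenyl group and silyloxy group in the right order around the ring. The two oxygens are born different and the side chain is in place, so no aryl metalation is needed. On these points it matches or beats the chosen route.
- Against: A8 combines a diazo ketone with an enedione Michael acceptor. A9 needs a multistep preparation from an ester through an ynolate. The ketene may be diverted by the remote ketone or the alkene of A9. A10 still has no pyran ring, which must be annulated at the one free ortho position after desilylation.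
- Comparison: counting the preparation of A8 and A9 and the later annulation, the sequence is clearly longer than the nine steps planned here. Its key step needs photochemistry and a diazo compound where the chosen route uses an organolithium addition of a long-established type.

Key step: step 5

Remark on the chemistry: 18 is achiral; the only geometrical element in the route is the Z alkene of the open-chain intermediates 9 and 10, which is inherited from the lactone ring.

## Route

Step 1
Reactants: 1 7-hydroxy-2H-chromen-2-one (umbelliferone); 2 2-methylbut-3-yn-2-ol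
Product: 4 7-[(2-methylbut-3-yn-2-yl)oxy]-2H-chromen-2-one, via 2-methylbut-3-yn-2-yl trifluoroacetate 3 (not isolated)
Conditions: 2, (CF3CO)2O, DBU, MeCN, −5 °C; then added to 1, DBU, CuCl2·2H2O (cat.), MeCN, 0 °C
Reagents that add atoms: none
Why: Copper-catalysed propargylic substitution of a tertiary propargylic ester by a phenoxide: 3 forms a copper acetylide that ionises to a copper-stabilised propargyl/allenylidene cation, which the DBU salt of the acidic 7-hydroxyl captures at the tertiary carbon. The lactone is inert to the non-nucleophilic amidine base.

Step 2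
Reactants: 4 7-[(2-methylbut-3-yn-2-yl)oxy]-2H-chromen-2-one
Product: 5 7-[(2-methylbut-3-en-2-yl)oxy]-2H-chromen-2-one
Conditions: H2 (1 atm), Pd on CaCO3 poisoned with Pb(OAc)2 (Lindlar type), quinoline, EtOAc, 25 °C, stopped after one equivalent
Reagents that add atoms: none
Why: Lindlar semihydrogenation: the poisoned palladium surface reduces the terminal alkyne far faster than the resulting alkene or the conjugated lactone C3=C4 bond, so uptake stops at the 1,1-dimethylallyl ether.

Step 3
Reactants: 5 7-[(2-methylbut-3-en-2-yl)oxy]-2H-chromen-2-one
Product: 7 7-hydroxy-8-(3-methylbut-2-en-1-yl)-2H-chromen-2-one (osthenol), via ortho-dienone 6 (not isolated)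
Conditions: PhNEt2, 130–150 °C, Ar
Reagents that add atoms: none
Why: Aromatic Claisen rearrangement: the [3,3] shift transfers the allyl unit with inversion, so the tertiary ether terminus on O7 becomes the primary prenyl terminus on carbon, and dienone 6 tautomerises to phenol 7. The shift uses the C7–C8 bond, which has the higher double-bond character in the coumarin, so C8 is preferred over C6; the gem-dimethyl group lowers the temperature needed.

Step 4
Reactants: 7 7-hydroxy-8-(3-methylbut-2-en-1-yl)-2H-chromen-2-one
Product: 8 7-(methoxymethoxy)-8-(3-methylbut-2-en-1-yl)-2H-chromen-2-one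
Conditions: MOMCl, i-Pr2NEt, CH2Cl2, 0 → 25 °C
Reagents that add atoms: chloromethyl methyl ether (MOMCl), COCCl
Why: O-alkylation of the phenoxide with a reactive α-chloro ether. The acetal resists organolithium reagents and later directs metalation to C6.

Step 5
Reactants: 8 7-(methoxymethoxy)-8-(3-methylbut-2-en-1-yl)-2H-chromen-2-one
Product: 11 7-(methoxymethoxy)-2,2-dimethyl-8-(3-methylbut-2-en-1-yl)-2H-chromene, via Z-enone phenoxide 9 (not isolated), via Z-allylic diol 10 (not isolated)
Conditions: CH3Li (3.5 equiv), THF, −78 → 0 °C; aq. NH4Cl; then PPTS (cat.), CH2Cl2, 25 °C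
Reagents that add atoms: methyllithium, [Li]C
Why: The first CH3Li adds to the lactone carbonyl (C2) and the tetrahedral adduct opens to the lithium phenoxide of Z-enone 9; the second adds 1,2 to the new methyl ketone, so both C2–CH3 bonds are formed and the quench gives the Z tertiary allylic alcohol 10. Catalytic pyridinium p-toluenesulfonate then ionises this alcohol to an allyl cation stabilised by the ortho phenol oxygen and the para acetal oxygen, and O1 closes onto C2. The pyran ring thus forms by a 6-exo-tet substitution at C2 running through the cation, which can equally be read as an oxa-6π electrocyclisation of the ortho-quinone methide. The closest known reaction type is the conversion of coumarins into 2,2-dimethyl-2H-chromenes by excess methyl organometallic followed by cyclodehydration. No stereocentre is created; the cis C3=C4 geometry needed for closure comes from the lactone ring and is kept because 9 is consumed at low temperature. The step needs 1,2- over 1,4-addition to 9, secured by the hard organolithium at −78 °C and by the electron-rich aryl group (ortho phenoxide, para alkoxy), which deactivates the β-carbon. It also needs ionisation of the allylic alcohol to outrun acetal cleavage and protonation of the prenyl alkene, which the high stability of the cation secures under a weak acid.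

Step 6
Reactants: 12 3-(4-hydroxyphenyl)propanoic acid (phloretic acid)
Product: 13 3-(4-hydroxyphenyl)-N-methoxy-N-methylpropanamide
Conditions: MeNH(OMe)·HCl, EDC·HCl, HOBt, N-methylmorpholine, CH2Cl2, 0 → 25 °C
Reagents that add atoms: N,O-dimethylhydroxylamine hydrochloride, CNOC.Cl
Why: Carbodiimide-mediated amide coupling: the hydroxybenzotriazole active ester is taken by the amine much faster than by the free phenol, so the phenol need not be protected first.

Step 7
Reactants: 13 3-(4-hydroxyphenyl)-N-methoxy-N-methylpropanamide
Product: 14 N-methoxy-3-[4-(methoxymethoxy)phenyl]-N-methylpropanamide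
Conditions: MOMCl, i-Pr2NEt, CH2Cl2, 0 → 25 °C
Reagents that add atoms: chloromethyl methyl ether (MOMCl), COCCl
Why: O-alkylation of the phenol as in step 4. Using the same acetal on both phenols lets one final operation remove both.

Step 8
Reactants: 11 7-(methoxymethoxy)-2,2-dimethyl-8-(3-methylbut-2-en-1-yl)-2H-chromene; 14 N-methoxy-3-[4-(methoxymethoxy)phenyl]-N-methylpropanamide
Product: 17 1-[7-(methoxymethoxy)-2,2-dimethyl-8-(3-methylbut-2-en-1-yl)-2H-chromen-6-yl]-3-[4-(methoxymethoxy)phenyl]propan-1-one, via C6 aryllithium 15 (not isolated), via chelated lithium hemiaminal 16 (not isolated)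
Conditions: s-BuLi, TMEDA, THF, −78 °C; then 14, −78 → 0 °C; aq. NH4Cl
Reagents that add atoms: none
Why: Directed ortho-metalation followed by Weinreb ketone synthesis: the acetal oxygens bind the alkyllithium and steer deprotonation to C6, the only ring position ortho to the C7 acetal because C8 carries the prenyl group. Aryllithium 15 adds to 14 to give the chelated adduct 16, which does not collapse before work-up, so no tertiary alcohol forms.

Step 9
Reactants: 17 1-[7-(methoxymethoxy)-2,2-dimethyl-8-(3-methylbut-2-en-1-yl)-2H-chromen-6-yl]-3-[4-(methoxymethoxy)phenyl]propan-1-one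
Product: 18 1-[7-hydroxy-2,2-dimethyl-8-(3-methylbut-2-en-1-yl)-2H-chromen-6-yl]-3-(4-hydroxyphenyl)propan-1-one
Conditions: HCl (1.25 M in MeOH), 0 → 25 °C
Reagents that add atoms: none
Why: Acid-catalysed transacetalisation to the solvent removes both methoxymethyl groups. The C7 acetal, ortho to the ketone, goes first, and the released hydroxyl is held in a hydrogen bond to the carbonyl, which lowers its tendency to add to the neighbouring prenyl alkene.

## Compound list

1 | 7-hydroxy-2H-chromen-2-one (umbelliferone) | O=c1ccc2ccc(O)cc2o1 | starting material
2 | 2-methylbut-3-yn-2-ol | CC(C)(O)C#C | starting material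
3 | 2-methylbut-3-yn-2-yl trifluoroacetate (formed in the flask) | C#CC(C)(C)OC(=O)C(F)(F)F | intermediate
4 | 7-[(2-methylbut-3-yn-2-yl)oxy]-2H-chromen-2-one | C#CC(C)(C)Oc1ccc2ccc(=O)oc2c1 | intermediate
5 | 7-[(2-methylbut-3-en-2-yl)oxy]-2H-chromen-2-one | C=CC(C)(C)Oc1ccc2ccc(=O)oc2c1 | intermediate
6 | 8-(3-methylbut-2-en-1-yl)-8H-chromene-2,7-dione (racemic, formed in the flask) | CC(C)=CCC1C(=O)C=CC2=C1OC(=O)C=C2 | intermediate
7 | 7-hydroxy-8-(3-methylbut-2-en-1-yl)-2H-chromen-2-one (osthenol) | CC(C)=CCc1c(O)ccc2ccc(=O)oc12 | intermediate
8 | 7-(methoxymethoxy)-8-(3-methylbut-2-en-1-yl)-2H-chromen-2-one | CC(C)=CCc1c(OCOC)ccc2ccc(=O)oc12 | intermediate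
9 | lithium 3-(methoxymethoxy)-2-(3-methylbut-2-en-1-yl)-6-[(1Z)-3-oxobut-1-en-1-yl]phenolate (formed in the flask) | CC(=O)/C=C\c1ccc(OCOC)c(CC=C(C)C)c1O[Li] | intermediate
10 | 2-[(1Z)-3-hydroxy-3-methylbut-1-en-1-yl]-5-(methoxymethoxy)-6-(3-methylbut-2-en-1-yl)phenol (formed in the flask) | CC(C)(O)/C=C\c1ccc(OCOC)c(CC=C(C)C)c1O | intermediate
11 | 7-(methoxymethoxy)-2,2-dimethyl-8-(3-methylbut-2-en-1-yl)-2H-chromene | CC(C)=CCc1c(OCOC)ccc2c1OC(C)(C)C=C2 | intermediate
12 | 3-(4-hydroxyphenyl)propanoic acid (phloretic acid) | OC(=O)CCc1ccc(O)cc1 | starting material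
13 | 3-(4-hydroxyphenyl)-N-methoxy-N-methylpropanamide | CON(C)C(=O)CCc1ccc(O)cc1 | intermediate
14 | N-methoxy-3-[4-(methoxymethoxy)phenyl]-N-methylpropanamide | CON(C)C(=O)CCc1ccc(OCOC)cc1 | intermediate
15 | [7-(methoxymethoxy)-2,2-dimethyl-8-(3-methylbut-2-en-1-yl)-2H-chromen-6-yl]lithium (formed in the flask) | CC(C)=CCc1c(OCOC)c([Li])cc2c1OC(C)(C)C=C2 | intermediate
16 | lithium 1-[methoxy(methyl)amino]-1-[7-(methoxymethoxy)-2,2-dimethyl-8-(3-methylbut-2-en-1-yl)-2H-chromen-6-yl]-3-[4-(methoxymethoxy)phenyl]propan-1-olate (racemic, formed in the flask) | CC(C)=CCc1c(OCOC)c(C(O[Li])(CCc2ccc(OCOC)cc2)N(C)OC)cc2c1OC(C)(C)C=C2 | intermediate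
17 | 1-[7-(methoxymethoxy)-2,2-dimethyl-8-(3-methylbut-2-en-1-yl)-2H-chromen-6-yl]-3-[4-(methoxymethoxy)phenyl]propan-1-one | CC(C)=CCc1c(OCOC)c(C(=O)CCc2ccc(OCOC)cc2)cc2c1OC(C)(C)C=C2 | intermediate
18 | 1-[7-hydroxy-2,2-dimethyl-8-(3-methylbut-2-en-1-yl)-2H-chromen-6-yl]-3-(4-hydroxyphenyl)propan-1-one | CC(C)=CCc1c(O)c(C(=O)CCc2ccc(O)cc2)cc2c1OC(C)(C)C=C2 | target

## Step count and risk

Total step count: 9. Longest linear sequence: 7 steps (steps 1, 2, 3, 4, 5, 8, 9, from 1 to 18); steps 6 and 7 form the two-step branch to amide 14.

**Step 5 (key step).**
- What may go wrong: the second methyl addition may stall because the organolithium enolises the methyl ketone of 9, or it may go in the conjugate sense at C4. In the acid stage the acetal may be lost, or the new phenol may add to the prenyl alkene.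
- Fallback (sets out from 2 through its trifluoroacetate 3, comes back at 11): the pyran is not derived from a lactone at all. Trifluoroacetate 3 is coupled under the copper-catalysed conditions of step 1 with an excess of resorcinol F1 to give 3-[(2-methylbut-3-yn-2-yl)oxy]phenol F2. Heating F2 (xylene, 140 °C) brings about propargyl Claisen rearrangement, 1,5-hydrogen shift and oxa-6π closure to 7-hydroxy-2,2-dimethyl-2H-chromene F3. MOMCl and i-Pr2NEt give 7-(methoxymethoxy)-2,2-dimethyl-2H-chromene F4. n-BuLi (THF, 0 °C) deprotonates C8 of F4, the position between the two oxygens, and transmetalation with CuBr·SMe2 followed by 1-bromo-3-methylbut-2-ene F5 gives 11.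
- Cost of the fallback: it gives up the regiochemical certainty of the coumarin, because the propargyl Claisen step can also go to the carbon between the two oxygens.

**Step 8.**
- What may go wrong: proton abstraction at the doubly activated benzylic–allylic CH2 of the prenyl group instead of at C6, or proton transfer from that CH2 to aryllithium 15 on warming. The alkyllithium may also add across the styrene-type C3=C4 bond, and 15 may enolise amide 14.
- Fallback (sets out from 11, comes back at 17): the carbon is introduced by electrophilic substitution, not by deprotonation. Vilsmeier–Haack formylation of 11 (POCl3, DMF, 0 → 25 °C, buffered NaOAc hydrolysis) attacks C6, which is para to O1 and ortho to O7, and gives 7-(methoxymethoxy)-2,2-dimethyl-8-(3-methylbut-2-en-1-yl)-2H-chromene-6-carbaldehyde F6. 1-(2-Bromoethyl)-4-(methoxymethoxy)benzene F7 is converted with magnesium into 2-[4-(methoxymethoxy)phenyl]ethylmagnesium bromide F8. Addition of F8 to F6 (THF, 0 °C) gives racemic 1-[7-(methoxymethoxy)-2,2-dimethyl-8-(3-methylbut-2-en-1-yl)-2H-chromen-6-yl]-3-[4-(methoxymethoxy)phenyl]propan-1-ol F9. Dess–Martin oxidation of F9 (NaHCO3, CH2Cl2) gives 17.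

**Step 3.**
- What may go wrong: fragmentation of the tertiary allyl ether back to 1 with loss of the C5 unit, partial migration to C6, and thermal addition of the new phenol to the prenyl alkene on prolonged heating.
- Fallback (sets out from 1, comes back at 8): the C8–prenyl bond is made by cross-coupling. Iodination of 1 (I2, KI, aq. NH3) gives 7-hydroxy-8-iodo-2H-chromen-2-one F10. MOMCl and i-Pr2NEt give 8-iodo-7-(methoxymethoxy)-2H-chromen-2-one F11. Stille coupling of F11 with tributyl(3-methylbut-2-en-1-yl)stannane F12 (Pd(PPh3)4, LiCl, DMF, 90 °C) gives 8.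
- Cost of the fallback: it is no longer than steps 1–4, but it depends on site-selective iodination and on transfer of the prenyl group without allylic transposition, which the sigmatropic route does not.

**Step 9.**
- What may go wrong: acid-catalysed addition of the freed C7 hydroxyl to the prenyl alkene (closure of a second, saturated pyran), or addition of solvent to the chromene C3=C4 bond. The ring B acetal is the slower one, which prolongs the acid exposure.
- Fallback (sets out from 7 and 13, comes back at 18): both phenols are masked with fluoride-labile groups so that no acid is used at the end. Phenol 7 with 2-(trimethylsilyl)ethoxymethyl chloride and i-Pr2NEt gives 8-(3-methylbut-2-en-1-yl)-7-{[2-(trimethylsilyl)ethoxy]methoxy}-2H-chromen-2-one F13. The conditions of step 5 convert F13 into 2,2-dimethyl-8-(3-methylbut-2-en-1-yl)-7-{[2-(trimethylsilyl)ethoxy]methoxy}-2H-chromene F14. Amide 13 with t-BuMe2SiCl and imidazole gives 3-[4-(tert-butyldimethylsilyloxy)phenyl]-N-methoxy-N-methylpropanamide F15. Metalation of F14 and addition to F15 as in step 8 give 3-[4-(tert-butyldimethylsilyloxy)phenyl]-1-(2,2-dimethyl-8-(3-methylbut-2-en-1-yl)-7-{[2-(trimethylsilyl)ethoxy]methoxy}-2H-chromen-6-yl)propan-1-one F16. Bu4NF (THF, then DMPU, 50 °C) removes both groups from F16 and gives 18.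

## Further compounds

F1 | step 5 | benzene-1,3-diol (resorcinol) | Oc1cccc(O)c1
F2 | step 5 | 3-[(2-methylbut-3-yn-2-yl)oxy]phenol | C#CC(C)(C)Oc1cccc(O)c1
F3 | step 5 | 7-hydroxy-2,2-dimethyl-2H-chromene | CC1(C)C=Cc2ccc(O)cc2O1
F4 | step 5 | 7-(methoxymethoxy)-2,2-dimethyl-2H-chromene | COCOc1ccc2C=CC(C)(C)Oc2c1
F5 | step 5 | 1-bromo-3-methylbut-2-ene | CC(C)=CCBr
F6 | step 8 | 7-(methoxymethoxy)-2,2-dimethyl-8-(3-methylbut-2-en-1-yl)-2H-chromene-6-carbaldehyde | CC(C)=CCc1c(OCOC)c(C=O)cc2c1OC(C)(C)C=C2
F7 | step 8 | 1-(2-bromoethyl)-4-(methoxymethoxy)benzene | COCOc1ccc(CCBr)cc1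
F8 | step 8 | 2-[4-(methoxymethoxy)phenyl]ethylmagnesium bromide | COCOc1ccc(CC[Mg]Br)cc1
F9 | step 8 | 1-[7-(methoxymethoxy)-2,2-dimethyl-8-(3-methylbut-2-en-1-yl)-2H-chromen-6-yl]-3-[4-(methoxymethoxy)phenyl]propan-1-ol (racemic) | CC(C)=CCc1c(OCOC)c(C(O)CCc2ccc(OCOC)cc2)cc2c1OC(C)(C)C=C2
F10 | step 3 | 7-hydroxy-8-iodo-2H-chromen-2-one | Oc1ccc2ccc(=O)oc2c1I
F11 | step 3 | 8-iodo-7-(methoxymethoxy)-2H-chromen-2-one | COCOc1ccc2ccc(=O)oc2c1I
F12 | step 3 | tributyl(3-methylbut-2-en-1-yl)stannane | CC(C)=CC[Sn](CCCC)(CCCC)CCCC
F13 | step 9 | 8-(3-methylbut-2-en-1-yl)-7-{[2-(trimethylsilyl)ethoxy]methoxy}-2H-chromen-2-one | CC(C)=CCc1c(OCOCC[Si](C)(C)C)ccc2ccc(=O)oc12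
F14 | step 9 | 2,2-dimethyl-8-(3-methylbut-2-en-1-yl)-7-{[2-(trimethylsilyl)ethoxy]methoxy}-2H-chromene | CC(C)=CCc1c(OCOCC[Si](C)(C)C)ccc2c1OC(C)(C)C=C2
F15 | step 9 | 3-[4-(tert-butyldimethylsilyloxy)phenyl]-N-methoxy-N-methylpropanamide | CON(C)C(=O)CCc1ccc(O[Si](C)(C)C(C)(C)C)cc1
F16 | step 9 | 3-[4-(tert-butyldimethylsilyloxy)phenyl]-1-(2,2-dimethyl-8-(3-methylbut-2-en-1-yl)-7-{[2-(trimethylsilyl)ethoxy]methoxy}-2H-chromen-6-yl)propan-1-one | CC(C)=CCc1c(OCOCC[Si](C)(C)C)c(C(=O)CCc2ccc(O[Si](C)(C)C(C)(C)C)cc2)cc2c1OC(C)(C)C=C2
A1 | alternative 1 | dimethyl malonate | COC(=O)CC(=O)OC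
A2 | alternative 1 | 7-methylocta-1,6-dien-3-one | C=CC(=O)CCC=C(C)C
A3 | alternative 1 | methyl 2-hydroxy-3-(3-methylbut-2-en-1-yl)-4-oxocyclohex-2-ene-1-carboxylate (racemic, enol form) | COC(=O)C1CCC(=O)C(CC=C(C)C)=C1O
A4 | alternative 2 | 5-{3-[4-(tert-butyldimethylsilyloxy)phenyl]propanoyl}-2,4-dihydroxy-3-(3-methylbut-2-en-1-yl)benzaldehyde | O=Cc1cc(C(=O)CCc2ccc(O[Si](C)(C)C(C)(C)C)cc2)c(O)c(CC=C(C)C)c1O
A5 | alternative 2 | dibenzylamine | C(NCc1ccccc1)c1ccccc1
A6 | alternative 2 | 2-methylprop-1-enylboronic acid | CC(C)=CB(O)O
A7 | alternative 2 | 3-[4-(tert-butyldimethylsilyloxy)phenyl]-1-[7-hydroxy-2,2-dimethyl-8-(3-methylbut-2-en-1-yl)-2H-chromen-6-yl]propan-1-one | CC(C)=CCc1c(O)c(C(=O)CCc2ccc(O[Si](C)(C)C(C)(C)C)cc2)cc2c1OC(C)(C)C=C2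
A8 | alternative 3 | (3E)-1-diazo-7-[4-(methoxymethoxy)phenyl]hept-3-ene-2,5-dione | [N-]=[N+]=CC(=O)/C=C/C(=O)CCc1ccc(OCOC)cc1
A9 | alternative 3 | triisopropyl[(5-methylhex-4-en-1-yn-1-yl)oxy]silane | CC(C)=CCC#CO[Si](C(C)C)(C(C)C)C(C)C
A10 | alternative 3 | 1-[2-hydroxy-3-(3-methylbut-2-en-1-yl)-4-(triisopropylsilyloxy)phenyl]-3-[4-(methoxymethoxy)phenyl]propan-1-one | CC(C)=CCc1c(O[Si](C(C)C)(C(C)C)C(C)C)ccc(C(=O)CCc2ccc(OCOC)cc2)c1O
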